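**Retrosynthetic overview**
1. Target ⇐ C6-vinyl acid ⇐ C6-formyl acid ⇐ C6-(1,2-diol): the C6 ethyl group is carried as the two carbons of a Sharpless epoxy alcohol.
2. Key disconnection: both C–O bonds of the peroxide are cut back to H2O2 and two electrophilic carbons. C6 is a tertiary vinyl epoxide (opened with inversion) and C3 is the alkyl carbon of a β-lactone (opened with inversion, which frees the CH2CO2H arm).
3. β-Lactone ⇐ catalytic asymmetric ketene–aldehyde [2+2] on an α-ethyl aldehyde (C3 by catalyst); C4 ⇐ Evans alkylation with a (Z)-2-iodoallyl bromide.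
4. C6–C7 bond ⇐ Negishi carboalumination/cross-coupling of (S)-4-ethyloct-1-yne (from hex-1-ene by Zr-catalysed asymmetric carboalumination) with the vinyl iodide.
5. Ring order: the 1,2-dioxane is the only ring of the target and is closed once, in step 13; the β-lactone is a transient ring made in step 10 and consumed in step 13.

Assumption: locants C1–C10 in the Why lines follow the target acid (C1 = CO2H; C3, C4, C6 = ring carbons; C7=C8 = side-chain alkene; C10 = side-chain stereocentre). The sense of induction of (+)-(NMI)2ZrCl2 (step 1) and of O-trimethylsilylquinidine (step 10) is taken from the nearest literature models, and the mirror-image catalyst would be used if either proves opposite. Both catalysts and anhydrous ethereal H2O2 are treated as stock reagents.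

**Route**

Step 1
Reactants: 1 hex-1-ene
Product: 3 (3S)-3-(iodomethyl)heptane, via alkylalane 2 (not isolated)
Conditions: Et3Al, (+)-(NMI)2ZrCl2 (NMI = 1-neomenthylindenyl; 5 mol %), CH2Cl2, 0 °C to rt; then I2, THF, 0 °C
Reagents that add atoms: triethylaluminium, CC[Al](CC)CC; iodine, II
Why: Negishi zirconium-catalysed asymmetric carboalumination adds ethyl and aluminium across one face of the terminal alkene (sets C10, about 90–93% ee expected), and iodinolysis of the C–Al bond does not touch the new stereocentre.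

Step 2
Reactants: 3 (3S)-3-(iodomethyl)heptane
Product: 4 (4S)-4-ethyloct-1-yne
Conditions: LiC≡CH·H2NCH2CH2NH2, DMSO, 15 °C to rt
Reagents that add atoms: lithium acetylide ethylenediamine complex, [Li+].[C-]#C.NCCN
Why: SN2 alkylation of acetylide by the primary iodide in DMSO, with the stereocentre β to the reacting carbon and therefore untouched.

Step 3
Reactants: 5 2-[(tert-butyldimethylsilyl)oxy]acetaldehyde; 6 ethyl 2-(triphenyl-λ5-phosphanylidene)acetate
Product: 8 ethyl (2Z)-4-[(tert-butyldimethylsilyl)oxy]-2-iodobut-2-enoate, via iodo ylide 7 (not isolated)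
Conditions: N-iodosuccinimide, CH2Cl2, −20 °C; then 5, −20 °C to rt
Reagents that add atoms: N-iodosuccinimide, O=C1CCC(=O)N1I
Why: one-pot ylide iodination and Wittig olefination, in which the stabilised iodo ylide places the ester trans to the CH2OSi group so that iodine and CH2OSi end up cis (Z), the geometry that later defines C6.

Step 4
Reactants: 8 ethyl (2Z)-4-[(tert-butyldimethylsilyl)oxy]-2-iodobut-2-enoate
Product: 9 (2Z)-4-[(tert-butyldimethylsilyl)oxy]-2-iodobut-2-en-1-ol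
Conditions: iBu2AlH (2.2 equiv), CH2Cl2, −78 °C
Reagents that add atoms: none
Why: 1,2-reduction of the enoate by the aluminium hydride at low temperature leaves the vinyl iodide, the alkene geometry and the silyl ether intact.

Step 5
Reactants: 9 (2Z)-4-[(tert-butyldimethylsilyl)oxy]-2-iodobut-2-en-1-ol
Product: 10 {[(2Z)-4-bromo-3-iodobut-2-en-1-yl]oxy}(tert-butyl)dimethylsilane
Conditions: CBr4, PPh3, CH2Cl2, 0 °C
Reagents that add atoms: carbon tetrabromide, BrC(Br)(Br)Br
Why: Appel bromination of the primary allylic alcohol proceeds by SN2 at CH2 under cold neutral conditions without allylic transposition.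

Step 6
Reactants: 11 (4S)-4-benzyl-3-butanoyl-1,3-oxazolidin-2-one; 10 {[(2Z)-4-bromo-3-iodobut-2-en-1-yl]oxy}(tert-butyl)dimethylsilane
Product: 13 (4S)-4-benzyl-3-[(2R,4Z)-6-[(tert-butyldimethylsilyl)oxy]-2-ethyl-4-iodohex-4-enoyl]-1,3-oxazolidin-2-one, via sodium enolate 12 (not isolated)
Conditions: NaN(SiMe3)2, THF, −78 °C; then 10, −78 to −45 °C
Reagents that add atoms: none
Why: Evans asymmetric alkylation, in which the chelated Z-enolate is alkylated by the allylic bromide on the face opposite the benzyl group, setting C4 (2R in this compound, d.r. above 95:5 expected).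

Step 7
Reactants: 13 (4S)-4-benzyl-3-[(2R,4Z)-6-[(tert-butyldimethylsilyl)oxy]-2-ethyl-4-iodohex-4-enoyl]-1,3-oxazolidin-2-one
Product: 14 (2R,4Z)-6-[(tert-butyldimethylsilyl)oxy]-2-ethyl-4-iodohex-4-en-1-ol
Conditions: LiBH4, MeOH (1 equiv), Et2O, 0 °C
Reagents that add atoms: none
Why: reductive removal of the oxazolidinone auxiliary by borohydride attacks the exocyclic acyl group without epimerising C4 or touching the vinyl iodide.

Step 8
Reactants: 4 (4S)-4-ethyloct-1-yne; 14 (2R,4Z)-6-[(tert-butyldimethylsilyl)oxy]-2-ethyl-4-iodohex-4-en-1-ol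
Product: 16 (2R,4Z,5E,8S)-4-{2-[(tert-butyldimethylsilyl)oxy]ethylidene}-2,8-diethyl-6-methyldodec-5-en-1-ol, via alkenylalane 15 (not isolated)
Conditions: 4, Me3Al, Cp2ZrCl2 (20 mol %), CH2Cl2, 0 °C to rt; then 14 (premixed with 1 equiv Me3Al), ZnCl2 (cocatalyst), Pd(PPh3)4 (5 mol %), THF, rt
Reagents that add atoms: trimethylaluminium, C[Al](C)C
Why: Negishi zirconium-catalysed syn-carboalumination gives the (E)-2-methylalkenylalane regioselectively, and the palladium-catalysed Negishi cross-coupling with the vinyl iodide retains geometry at both partners, giving the (E) C7=C8 alkene and a dienyl system of defined geometry.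

Step 9
Reactants: 16 (2R,4Z,5E,8S)-4-{2-[(tert-butyldimethylsilyl)oxy]ethylidene}-2,8-diethyl-6-methyldodec-5-en-1-ol
Product: 17 (2R,4Z,5E,8S)-4-{2-[(tert-butyldimethylsilyl)oxy]ethylidene}-2,8-diethyl-6-methyldodec-5-enal
Conditions: TEMPO (10 mol %), PhI(OAc)2, CH2Cl2, rt
Reagents that add atoms: none
Why: nitroxyl-catalysed oxidation of the primary alcohol stops at the aldehyde under near-neutral conditions that neither epimerise C4 nor touch the diene.

Step 10
Reactants: 17 (2R,4Z,5E,8S)-4-{2-[(tert-butyldimethylsilyl)oxy]ethylidene}-2,8-diethyl-6-methyldodec-5-enal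
Product: 18 (4S)-4-[(3R,5Z,6E,9S)-5-{2-[(tert-butyldimethylsilyl)oxy]ethylidene}-9-ethyl-7-methyltridec-6-en-3-yl]oxetan-2-one
Conditions: CH3COCl, iPr2NEt, O-trimethylsilylquinidine (10 mol %), LiClO4, CH2Cl2/Et2O, −78 to −40 °C
Reagents that add atoms: acetyl chloride, CC(Cl)=O
Why: alkaloid/LiClO4-catalysed acyl halide–aldehyde cyclocondensation (formal ketene–aldehyde [2+2]), in which the quinidine-derived ammonium enolate adds to one aldehyde face under catalyst control, setting C3 as the (S)-lactone carbon and installing C1–C2 at the acid oxidation level.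

Step 11
Reactants: 18 (4S)-4-[(3R,5Z,6E,9S)-5-{2-[(tert-butyldimethylsilyl)oxy]ethylidene}-9-ethyl-7-methyltridec-6-en-3-yl]oxetan-2-one
Product: 19 (4S)-4-[(3R,5Z,6E,9S)-9-ethyl-5-(2-hydroxyethylidene)-7-methyltridec-6-en-3-yl]oxetan-2-one
Conditions: HF·pyridine, THF, 0 °C
Reagents that add atoms: none
Why: fluoride-mediated cleavage of the primary allylic silyl ether under buffered, mildly acidic conditions that the β-lactone and the diene tolerate.

Step 12
Reactants: 19 (4S)-4-[(3R,5Z,6E,9S)-9-ethyl-5-(2-hydroxyethylidene)-7-methyltridec-6-en-3-yl]oxetan-2-one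
Product: 20 (4S)-4-[(2R)-1-{(2S,3R)-2-[(1E,4S)-4-ethyl-2-methyloct-1-en-1-yl]-3-(hydroxymethyl)oxiran-2-yl}butan-2-yl]oxetan-2-one
Conditions: Ti(OiPr)4 (20 mol %), D-(−)-diisopropyl tartrate (24 mol %), tBuOOH, 4 Å molecular sieves, CH2Cl2, −20 °C
Reagents that add atoms: tert-butyl hydroperoxide, CC(C)(C)OO
Why: Sharpless asymmetric epoxidation is chemoselective for the allylic-alcohol alkene of the diene and, with the D-tartrate, delivers oxygen to the face that gives the (2S,3R)-oxirane, placing the C6 oxygen on the side opposite to the one required after inversion.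

Step 13
Reactants: 20 (4S)-4-[(2R)-1-{(2S,3R)-2-[(1E,4S)-4-ethyl-2-methyloct-1-en-1-yl]-3-(hydroxymethyl)oxiran-2-yl}butan-2-yl]oxetan-2-one
Product: 22 2-[(3R,4R,6R)-6-[(1R)-1,2-dihydroxyethyl]-4-ethyl-6-[(1E,4S)-4-ethyl-2-methyloct-1-en-1-yl]-1,2-dioxan-3-yl]acetic acid, via hydroperoxide 21 (not isolated)
Conditions: anhydrous H2O2 in Et2O (10 equiv), camphorsulfonic acid (5 mol %), −20 °C; aqueous wash and solvent switch; then Cs2CO3, DMF, 0 °C, high dilution; 1 M HCl work-up
Reagents that add atoms: hydrogen peroxide, OO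
Why: Proposed new method: acid-catalysed perhydrolysis opens the tertiary vinyl epoxide at the allylic, more substituted carbon with inversion (borderline SN2, as in the known perhydrolysis of trisubstituted epoxides and the Lewis-acid opening of tertiary oxetanes by H2O2) to give hydroperoxide 21, whose cesium peroxy anion (far more acidic and nucleophilic than the neighbouring alcohols) then attacks C3 of the β-lactone in a 6-exo-tet SN2 alkyl–oxygen cleavage with inversion (closest known reactions: SN2 opening of 4-alkyl β-lactones by azide or thiolate, ring expansion of β-lactones by tethered oxygen nucleophiles, and cyclisation of hydroperoxy sulfonates to 1,2-dioxanes), closing the 1,2-dioxane and freeing the CH2CO2H arm with C3 and C6 both set by stereospecific inversion.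

Step 14
Reactants: 22 2-[(3R,4R,6R)-6-[(1R)-1,2-dihydroxyethyl]-4-ethyl-6-[(1E,4S)-4-ethyl-2-methyloct-1-en-1-yl]-1,2-dioxan-3-yl]acetic acid
Product: 23 2-[(3R,4R,6R)-4-ethyl-6-[(1E,4S)-4-ethyl-2-methyloct-1-en-1-yl]-6-formyl-1,2-dioxan-3-yl]acetic acid
Conditions: NaIO4, THF/H2O, 0 °C
Reagents that add atoms: none
Why: periodate glycol cleavage of the 1,2-diol gives the C6 aldehyde, which has no α-hydrogen and so cannot epimerise, while peroxide, alkene and acid are inert to periodate.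

Step 15
Reactants: 23 2-[(3R,4R,6R)-4-ethyl-6-[(1E,4S)-4-ethyl-2-methyloct-1-en-1-yl]-6-formyl-1,2-dioxan-3-yl]acetic acid
Product: 24 2-[(3R,4R,6S)-6-ethenyl-4-ethyl-6-[(1E,4S)-4-ethyl-2-methyloct-1-en-1-yl]-1,2-dioxan-3-yl]acetic acid
Conditions: Ph3PCH3Br (3 equiv), KN(SiMe3)2 (2.9 equiv), THF, 0 °C; then 23, −78 to 0 °C
Reagents that add atoms: methyltriphenylphosphonium bromide, C[P+](c1ccccc1)(c1ccccc1)c1ccccc1.[Br-]
Why: Wittig methylenation of the hindered, non-enolisable aldehyde, in which the first equivalent of ylide only deprotonates the acid and the resulting carboxylate protects the β-peroxy acid against base-induced ring opening.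

Step 16
Reactants: 24 2-[(3R,4R,6S)-6-ethenyl-4-ethyl-6-[(1E,4S)-4-ethyl-2-methyloct-1-en-1-yl]-1,2-dioxan-3-yl]acetic acid
Product: 25 2-[(3R,4R,6R)-4,6-diethyl-6-[(1E,4S)-4-ethyl-2-methyloct-1-en-1-yl]-1,2-dioxan-3-yl]acetic acid (target, CNP0229029.2)
Conditions: 2-nitrobenzenesulfonylhydrazide, Et3N, CH2Cl2, rt
Reagents that add atoms: none
Why: diimide reduction (concerted syn hydrogen transfer) reduces the monosubstituted vinyl group far faster than the trisubstituted C7=C8 alkene and does not cleave the O–O bond, turning the vinyl group into the C6 ethyl group.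

**Compound list**

1 | hex-1-ene | C=CCCCC | starting material
2 | diethyl[(2S)-2-ethylhexyl]alumane | CCCC[C@H](CC)C[Al](CC)CC | intermediate
3 | (3S)-3-(iodomethyl)heptane | CCCC[C@H](CC)CI | intermediate
4 | (4S)-4-ethyloct-1-yne | CCCC[C@H](CC)CC#C | intermediate
5 | 2-[(tert-butyldimethylsilyl)oxy]acetaldehyde | O=CCO[Si](C)(C)C(C)(C)C | starting material
6 | ethyl 2-(triphenyl-λ5-phosphanylidene)acetate | CCOC(=O)C=P(c1ccccc1)(c1ccccc1)c1ccccc1 | starting material
7 | ethyl 2-iodo-2-(triphenyl-λ5-phosphanylidene)acetate | CCOC(=O)C(I)=P(c1ccccc1)(c1ccccc1)c1ccccc1 | intermediate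
8 | ethyl (2Z)-4-[(tert-butyldimethylsilyl)oxy]-2-iodobut-2-enoate | CCOC(=O)/C(I)=C/CO[Si](C)(C)C(C)(C)C | intermediate
9 | (2Z)-4-[(tert-butyldimethylsilyl)oxy]-2-iodobut-2-en-1-ol | OC/C(I)=C/CO[Si](C)(C)C(C)(C)C | intermediate
10 | {[(2Z)-4-bromo-3-iodobut-2-en-1-yl]oxy}(tert-butyl)dimethylsilane | BrC/C(I)=C/CO[Si](C)(C)C(C)(C)C | intermediate
11 | (4S)-4-benzyl-3-butanoyl-1,3-oxazolidin-2-one | CCCC(=O)N1[C@@H](Cc2ccccc2)COC1=O | starting material
12 | sodium (1Z)-1-[(4S)-4-benzyl-2-oxo-1,3-oxazolidin-3-yl]but-1-en-1-olate | CC/C=C(\[O-])N1[C@@H](Cc2ccccc2)COC1=O.[Na+] | intermediate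
13 | (4S)-4-benzyl-3-[(2R,4Z)-6-[(tert-butyldimethylsilyl)oxy]-2-ethyl-4-iodohex-4-enoyl]-1,3-oxazolidin-2-one | CC[C@H](C/C(I)=C/CO[Si](C)(C)C(C)(C)C)C(=O)N1[C@@H](Cc2ccccc2)COC1=O | intermediate
14 | (2R,4Z)-6-[(tert-butyldimethylsilyl)oxy]-2-ethyl-4-iodohex-4-en-1-ol | CC[C@H](C/C(I)=C/CO[Si](C)(C)C(C)(C)C)CO | intermediate
15 | [(1E,4S)-4-ethyl-2-methyloct-1-en-1-yl]dimethylalumane | CCCC[C@H](CC)C/C(C)=C/[Al](C)C | intermediate
16 | (2R,4Z,5E,8S)-4-{2-[(tert-butyldimethylsilyl)oxy]ethylidene}-2,8-diethyl-6-methyldodec-5-en-1-ol | CCCC[C@H](CC)C/C(C)=C/C(C[C@@H](CC)CO)=C\CO[Si](C)(C)C(C)(C)C | intermediate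
17 | (2R,4Z,5E,8S)-4-{2-[(tert-butyldimethylsilyl)oxy]ethylidene}-2,8-diethyl-6-methyldodec-5-enal | CCCC[C@H](CC)C/C(C)=C/C(C[C@@H](CC)C=O)=C\CO[Si](C)(C)C(C)(C)C | intermediate
18 | (4S)-4-[(3R,5Z,6E,9S)-5-{2-[(tert-butyldimethylsilyl)oxy]ethylidene}-9-ethyl-7-methyltridec-6-en-3-yl]oxetan-2-one | CCCC[C@H](CC)C/C(C)=C/C(C[C@@H](CC)[C@@H]1CC(=O)O1)=C\CO[Si](C)(C)C(C)(C)C | intermediate
19 | (4S)-4-[(3R,5Z,6E,9S)-9-ethyl-5-(2-hydroxyethylidene)-7-methyltridec-6-en-3-yl]oxetan-2-one | CCCC[C@H](CC)C/C(C)=C/C(C[C@@H](CC)[C@@H]1CC(=O)O1)=C\CO | intermediate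
20 | (4S)-4-[(2R)-1-{(2S,3R)-2-[(1E,4S)-4-ethyl-2-methyloct-1-en-1-yl]-3-(hydroxymethyl)oxiran-2-yl}butan-2-yl]oxetan-2-one | CCCC[C@H](CC)C/C(C)=C/[C@]2(C[C@@H](CC)[C@@H]1CC(=O)O1)O[C@@H]2CO | intermediate
21 | (4S)-4-[(3R,5R,6E,9S)-5-[(1R)-1,2-dihydroxyethyl]-9-ethyl-5-hydroperoxy-7-methyltridec-6-en-3-yl]oxetan-2-one | CCCC[C@H](CC)C/C(C)=C/[C@](OO)(C[C@@H](CC)[C@@H]1CC(=O)O1)[C@H](O)CO | intermediate
22 | 2-[(3R,4R,6R)-6-[(1R)-1,2-dihydroxyethyl]-4-ethyl-6-[(1E,4S)-4-ethyl-2-methyloct-1-en-1-yl]-1,2-dioxan-3-yl]acetic acid | CCCC[C@H](CC)C/C(C)=C/[C@@]1([C@H](O)CO)C[C@@H](CC)[C@@H](CC(=O)O)OO1 | intermediate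
23 | 2-[(3R,4R,6R)-4-ethyl-6-[(1E,4S)-4-ethyl-2-methyloct-1-en-1-yl]-6-formyl-1,2-dioxan-3-yl]acetic acid | CCCC[C@H](CC)C/C(C)=C/[C@@]1(C=O)C[C@@H](CC)[C@@H](CC(=O)O)OO1 | intermediate
24 | 2-[(3R,4R,6S)-6-ethenyl-4-ethyl-6-[(1E,4S)-4-ethyl-2-methyloct-1-en-1-yl]-1,2-dioxan-3-yl]acetic acid | CCCC[C@H](CC)C/C(C)=C/[C@@]1(C=C)C[C@@H](CC)[C@@H](CC(=O)O)OO1 | intermediate
25 | 2-[(3R,4R,6R)-4,6-diethyl-6-[(1E,4S)-4-ethyl-2-methyloct-1-en-1-yl]-1,2-dioxan-3-yl]acetic acid | CCCC[C@H](CC)C/C(C)=C/[C@@]1(CC)C[C@@H](CC)[C@@H](CC(=O)O)OO1 | target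

**Totals**

Total step count: 16.
Longest linear sequence: 14 steps (steps 3 to 16, from 5 and 6 to 25).

**The three steps most likely to fail**

Step 13 (H2O2 stitching). The perhydrolysis at the tertiary allylic carbon may leak through an allyl cation (loss of C6 configuration, 1,4-attack). The peroxy anion may also attack the lactone carbonyl or the β-hydroxy hydroperoxide may fragment, instead of alkylating C3. The fallback sets out from 17 and comes back at 22. It gives up the β-lactone as C3 electrophile and closes the ring by conjugate addition. Horner–Wadsworth–Emmons reaction of 17 with triethyl phosphonoacetate (LiCl, DBU, MeCN) gives ethyl (2E,4R,6Z,7E,10S)-6-{2-[(tert-butyldimethylsilyl)oxy]ethylidene}-4,10-diethyl-8-methyltetradeca-2,7-dienoate F1. HF·pyridine gives ethyl (2E,4R,6Z,7E,10S)-4,10-diethyl-6-(2-hydroxyethylidene)-8-methyltetradeca-2,7-dienoate F2. Sharpless epoxidation as in step 12 gives ethyl (2E,4R)-4-ethyl-5-{(2S,3R)-2-[(1E,4S)-4-ethyl-2-methyloct-1-en-1-yl]-3-(hydroxymethyl)oxiran-2-yl}pent-2-enoate F3. Perhydrolysis (H2O2 in Et2O, camphorsulfonic acid, −20 °C) gives ethyl (2E,4R,6R,7E,10S)-6-[(1R)-1,2-dihydroxyethyl]-4,10-diethyl-6-hydroperoxy-8-methyltetradeca-2,7-dienoate F4. Et2NH in CF3CH2OH then triggers intramolecular oxa-Michael addition to ethyl 2-[(3R,4R,6R)-6-[(1R)-1,2-dihydroxyethyl]-4-ethyl-6-[(1E,4S)-4-ethyl-2-methyloct-1-en-1-yl]-1,2-dioxan-3-yl]acetate F5, with the C3 epimer removed by chromatography. LiOH in THF/H2O at 0 °C returns 22. This fallback does not remove the perhydrolysis risk at C6; it only replaces the untested lactone alkylation.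

Step 12 (Sharpless epoxidation). The alkenyl group sits cis to the CH2OH (a slow substrate class), the β-lactone can be attacked by titanium alkoxides, and the tertiary vinyl epoxide is acid-labile. The fallback sets out from 19 and comes back at 20. It replaces reagent-controlled epoxidation by hydroxyl-directed epoxidation without a chiral reagent, followed by separation. VO(acac)2 and tBuOOH in CH2Cl2 at 0 °C epoxidise only the allylic-alcohol alkene and give 20 together with its oxirane diastereomer (4S)-4-[(2R)-1-{(2R,3S)-2-[(1E,4S)-4-ethyl-2-methyloct-1-en-1-yl]-3-(hydroxymethyl)oxiran-2-yl}butan-2-yl]oxetan-2-one F6. The two are diastereomers because of the three existing stereocentres and are separated by chromatography; at most half of the material is carried on.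

Step 10 (ketene–aldehyde cyclocondensation). The α-branched, diene-bearing aldehyde may react sluggishly or with mismatched double diastereoselection. The fallback sets out from 17 and comes back at 18. It builds C3 by an auxiliary-controlled acetate aldol and closes the lactone afterwards. The dilithium enolate of (S)-2-hydroxy-1,2,2-triphenylethyl acetate (LiN(iPr)2, 2 equiv; MgBr2; THF, −115 °C) adds to 17 to give (1S)-2-hydroxy-1,2,2-triphenylethyl (3S,4R,6Z,7E,10S)-6-{2-[(tert-butyldimethylsilyl)oxy]ethylidene}-4,10-diethyl-3-hydroxy-8-methyltetradec-7-enoate F7. KOH in MeOH/H2O gives (3S,4R,6Z,7E,10S)-6-{2-[(tert-butyldimethylsilyl)oxy]ethylidene}-4,10-diethyl-3-hydroxy-8-methyltetradec-7-enoic acid F8. Benzenesulfonyl chloride in pyridine at 0 °C activates the carboxyl group and lactonises with retention at C3 to give 18.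

**Further compounds**

F1 | step 13 | ethyl (2E,4R,6Z,7E,10S)-6-{2-[(tert-butyldimethylsilyl)oxy]ethylidene}-4,10-diethyl-8-methyltetradeca-2,7-dienoate | CCCC[C@H](CC)C/C(C)=C/C(C[C@@H](CC)/C=C/C(=O)OCC)=C\CO[Si](C)(C)C(C)(C)C
F2 | step 13 | ethyl (2E,4R,6Z,7E,10S)-4,10-diethyl-6-(2-hydroxyethylidene)-8-methyltetradeca-2,7-dienoate | CCCC[C@H](CC)C/C(C)=C/C(C[C@@H](CC)/C=C/C(=O)OCC)=C\CO
F3 | step 13 | ethyl (2E,4R)-4-ethyl-5-{(2S,3R)-2-[(1E,4S)-4-ethyl-2-methyloct-1-en-1-yl]-3-(hydroxymethyl)oxiran-2-yl}pent-2-enoate | CCCC[C@H](CC)C/C(C)=C/[C@]2(C[C@@H](CC)/C=C/C(=O)OCC)O[C@@H]2CO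
F4 | step 13 | ethyl (2E,4R,6R,7E,10S)-6-[(1R)-1,2-dihydroxyethyl]-4,10-diethyl-6-hydroperoxy-8-methyltetradeca-2,7-dienoate | CCCC[C@H](CC)C/C(C)=C/[C@](OO)(C[C@@H](CC)/C=C/C(=O)OCC)[C@H](O)CO
F5 | step 13 | ethyl 2-[(3R,4R,6R)-6-[(1R)-1,2-dihydroxyethyl]-4-ethyl-6-[(1E,4S)-4-ethyl-2-methyloct-1-en-1-yl]-1,2-dioxan-3-yl]acetate | CCCC[C@H](CC)C/C(C)=C/[C@@]1([C@H](O)CO)C[C@@H](CC)[C@@H](CC(=O)OCC)OO1
F6 | step 12 | (4S)-4-[(2R)-1-{(2R,3S)-2-[(1E,4S)-4-ethyl-2-methyloct-1-en-1-yl]-3-(hydroxymethyl)oxiran-2-yl}butan-2-yl]oxetan-2-one | CCCC[C@H](CC)C/C(C)=C/[C@@]2(C[C@@H](CC)[C@@H]1CC(=O)O1)O[C@H]2CO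
F7 | step 10 | (1S)-2-hydroxy-1,2,2-triphenylethyl (3S,4R,6Z,7E,10S)-6-{2-[(tert-butyldimethylsilyl)oxy]ethylidene}-4,10-diethyl-3-hydroxy-8-methyltetradec-7-enoate | CCCC[C@H](CC)C/C(C)=C/C(C[C@@H](CC)[C@@H](O)CC(=O)O[C@@H](c1ccccc1)C(O)(c1ccccc1)c1ccccc1)=C\CO[Si](C)(C)C(C)(C)C
F8 | step 10 | (3S,4R,6Z,7E,10S)-6-{2-[(tert-butyldimethylsilyl)oxy]ethylidene}-4,10-diethyl-3-hydroxy-8-methyltetradec-7-enoic acid | CCCC[C@H](CC)C/C(C)=C/C(C[C@@H](CC)[C@@H](O)CC(=O)O)=C\CO[Si](C)(C)C(C)(C)C
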